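Ent-kaurane numbering is used. Everything rests on the C12–C13 bond of ring C (C8, C9, C11, C12, C13, C14): the unit C11(=O)–C12–C13–C16=C17 is the retron of an allylsilane alkylated at its γ-carbon by an α-keto electrophile. In the key step a Lewis acid-activated diazoketone (C11/C12) is captured by the allylsilane C13=C16–C17–Si of a cyclopentene: ring C closes, C13 is set, the C11 ketone appears and loss of silicon creates the exocyclic methylene. The precursor, ring A joined through C9 to a cyclopentene bearing quaternary C8, comes from a Diels–Alder reaction and an Ireland–Claisen rearrangement that fixes C8 and C9.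

Key step: step 21

Remark: ring A = C1–C5 and C10; C15 and C16 complete ring D; C6 and C19 are the carboxyl carbons, C7 the formyl carbon, C17 the methylene carbon, C18 and C20 the methyls; α is the face of ring A that carries C20.

Step 1
Reactants: 1 tert-butyl 3-methylbut-2-enoate
Product: 2 tert-butyl (2E)-3-methyl-4-oxobut-2-enoate
Conditions: SeO2, 1,4-dioxane, 100 °C
Reagents that add atoms: selenium dioxide, O=[Se]=O
Why: Riley oxidation (ene reaction then [2,3] shift) should oxidise the methyl group trans to the ester and give the (E)-enal.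

Step 2
Reactants: 3 tert-butyl acetate; 4 acrolein
Product: 5 tert-butyl 3-hydroxypent-4-enoate (racemic)
Conditions: LDA, THF, −78 °C; then 4; aq. NH4Cl
Reagents that add atoms: none
Why: Directed aldol addition of the lithium ester enolate to the aldehyde carbon of acrolein at low temperature.

Step 3
Reactants: 5 tert-butyl 3-hydroxypent-4-enoate
Product: 6 tert-butyl 3-oxopent-4-enoate
Conditions: Dess–Martin periodinane, CH2Cl2, 0 °C
Reagents that add atoms: none
Why: Dess–Martin oxidation of the allylic alcohol under neutral conditions should give the Michael-sensitive vinyl ketone (Nazarov-type reagent) without polymerisation.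

Step 4
Reactants: 6 tert-butyl 3-oxopent-4-enoate
Product: 7 tert-butyl (2Z)-3-[(tert-butyldimethylsilyl)oxy]penta-2,4-dienoate
Conditions: TBSOTf, Et3N, CH2Cl2, −78 → 0 °C
Reagents that add atoms: tert-butyldimethylsilyl triflate, CC(C)(C)[Si](C)(C)OS(=O)(=O)C(F)(F)F
Why: Soft enolisation and O-silylation of the β-keto ester should give the (Z)-silyl dienol ether (ester cis to OSi), the geometry that can adopt the s-cis diene.

Step 5
Reactants: 2 tert-butyl (2E)-3-methyl-4-oxobut-2-enoate; 7 tert-butyl (2Z)-3-[(tert-butyldimethylsilyl)oxy]penta-2,4-dienoate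
Product: 8 di-tert-butyl 3-formyl-3-methyl-6-[(tert-butyldimethylsilyl)oxy]cyclohex-5-ene-1,2-dicarboxylate (ring A; C10: CH3 α and CHO β; C5 ester α; C4 ester β; C3(OTBS)=C2)
Conditions: (S)-2-(o-tolyl)-CBS-oxazaborolidine·HNTf2 (10 mol %), CH2Cl2, −78 → −40 °C
Reagents that add atoms: none
Why: Catalytic enantioselective Diels–Alder reaction in which the formyl-bound cationic oxazaborolidine makes C5 the electrophilic terminus for the nucleophilic C4 of the 2-siloxydiene, suprafacial addition to the (E)-enal places the C9 formyl group trans to the C6 ester at C10/C5, the catalyst (enantiomer chosen for this antipode) sets their absolute sense, and the endo C4 centre is erased in step 7.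

Step 6
Reactants: 8 Diels–Alder adduct
Product: 9 di-tert-butyl 3-(2-methoxyethenyl)-3-methyl-6-[(tert-butyldimethylsilyl)oxy]cyclohex-5-ene-1,2-dicarboxylate (C9=C11 enol ether, E/Z mixture)
Conditions: Ph3P(CH2OMe)Cl, KHMDS, THF, −78 → 0 °C
Reagents that add atoms: (methoxymethyl)triphenylphosphonium chloride, COC[P+](c1ccccc1)(c1ccccc1)c1ccccc1.[Cl-]
Why: Wittig methoxymethylenation of the non-enolisable neopentyl aldehyde homologates C9 by C11 while esters and the silyl enol ether stay untouched.

Step 7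
Reactants: 9 enol ether
Product: 10 di-tert-butyl 3-(2-methoxyethenyl)-1,3-dimethyl-6-[(tert-butyldimethylsilyl)oxy]cyclohex-5-ene-1,2-dicarboxylate (C4: CH3 β, ester α)
Conditions: LDA, THF, −78 °C; MeI, −78 → −20 °C
Reagents that add atoms: iodomethane, CI
Why: Ester enolate alkylation in which A(1,3) strain holds the C5 ester pseudo-axial, so that MeI should enter C4 anti to it and place the C19 ester α, cis to C6 and C20.

Step 8
Reactants: 10 methylated silyl enol ether
Product: 11 di-tert-butyl 3-(2-methoxyethenyl)-1,3-dimethyl-6-(trifluoromethanesulfonyloxy)cyclohex-5-ene-1,2-dicarboxylate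
Conditions: CsF, PhNTf2, DME, 25 °C
Reagents that add atoms: N-phenylbis(trifluoromethanesulfonimide), O=S(=O)(N(c1ccccc1)S(=O)(=O)C(F)(F)F)C(F)(F)F
Why: Fluoride-induced conversion of the silyl enol ether into the enol triflate keeps the C3=C2 regiochemistry and prepares removal of the C3 oxygen.

Step 9
Reactants: 11 enol triflate
Product: 13 2-[2,3-bis(tert-butoxycarbonyl)-1,3-dimethyl-4-(trifluoromethanesulfonyloxy)cyclohex-4-en-1-yl]acetic acid, via aldehyde 12 (not isolated)
Conditions: 1 M HCl, THF, 0 °C; then NaClO2, NaH2PO4, 2-methylbut-2-ene, t-BuOH–H2O, 25 °C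
Reagents that add atoms: water, O; sodium chlorite, [Na+].[O-]Cl=O
Why: Mild acid hydrolysis of the methyl enol ether followed by Pinnick oxidation gives the C11 acid while the enol triflate and tert-butyl esters survive.

Step 10
Reactants: 13 enol triflate acid
Product: 14 2-[(1S,2S,3R)-2,3-bis(tert-butoxycarbonyl)-1,3-dimethylcyclohexyl]acetic acid
Conditions: H2 (1 atm), PtO2, Et3N, EtOAc, 25 °C
Reagents that add atoms: none
Why: Platinum-catalysed hydrogenolysis and hydrogenation of the enol triflate should reduce C3 to a methylene group (net deoxygenation).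

Step 11
Reactants: 15 3-bromocyclopent-2-en-1-one; 16 (tributylstannyl)methanol
Product: 17 3-(hydroxymethyl)cyclopent-2-en-1-one
Conditions: Pd(PPh3)4 (5 mol %), 1,4-dioxane, 90 °C
Reagents that add atoms: none
Why: Stille (Kosugi–Migita) hydroxymethylation of the β-bromo enone installs C7 on C8.

Step 12
Reactants: 17 3-(hydroxymethyl)cyclopent-2-en-1-one
Product: 18 3-(tert-butoxymethyl)cyclopent-2-en-1-one
Conditions: isobutylene, Amberlyst-15, CH2Cl2, 25 °C (sealed)
Reagents that add atoms: 2-methylpropene, CC(C)=C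
Why: Acid-catalysed addition of the primary alcohol to isobutylene gives a tert-butyl ether that is removed later together with the esters.

Step 13
Reactants: 18 3-(tert-butoxymethyl)cyclopent-2-en-1-one
Product: 19 (1S)-3-(tert-butoxymethyl)cyclopent-2-en-1-ol
Conditions: (R)-2-methyl-CBS-oxazaborolidine (10 mol %), BH3·SMe2, THF, −30 °C; MeOH
Reagents that add atoms: none
Why: Corey–Bakshi–Shibata reduction in which the alkenyl side acts as the large group, so the (R)-catalyst should deliver the (S)-carbinol (C13).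

Step 14
Reactants: 14 ring-A acetic acid; 19 (1S)-3-(tert-butoxymethyl)cyclopent-2-en-1-ol
Product: 20 (1S)-3-(tert-butoxymethyl)cyclopent-2-en-1-yl 2-[(1S,2S,3R)-2,3-bis(tert-butoxycarbonyl)-1,3-dimethylcyclohexyl]acetate
Conditions: DCC, DMAP (cat.), CH2Cl2, 0 → 25 °C
Reagents that add atoms: none
Why: Steglich esterification joins the two enantiopure fragments through the C11 carboxyl group.

Step 15
Reactants: 20 allylic ester
Product: 23 2-[(1S,2S,3R)-2,3-bis(tert-butoxycarbonyl)-1,3-dimethylcyclohexyl]-2-[1-(tert-butoxymethyl)cyclopent-2-en-1-yl]acetic acid (C8 and C9 as in the target), via silyl ketene acetal 21 (not isolated), via trimethylsilyl ester 22 (not isolated)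
Conditions: LDA, THF–DMPU, −78 °C; Me3SiCl; −78 → 60 °C; 1 M HCl
Reagents that add atoms: none
Why: Ireland–Claisen rearrangement in which the suprafacial [3,3] shift transfers the C13 carbinol chirality to quaternary C8, and C9 should follow because the bulky ring-A group must point away from the cyclopentene ring (boat from the ketene acetal with ring A cis to OSi, chair from the other geometry, both giving the same C8/C9 relationship).

Step 16
Reactants: 23 cyclopentene acid
Product: 24 2-[ring A]-2-[1-(tert-butoxymethyl)-4-oxocyclopent-2-en-1-yl]acetic acid (C16 ketone, C13=C14)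
Conditions: Rh2(cap)4 (dirhodium tetracaprolactamate, 1 mol %), t-BuOOH (70 % in H2O), ClCH2CH2Cl, 40 °C
Reagents that add atoms: tert-butyl hydroperoxide, CC(C)(C)OO
Why: Catalytic allylic oxidation is regiospecific because C16 is the only allylic CH2 (C8 is quaternary).

Step 17
Reactants: 24 enone acid
Product: 25 2-[ring A]-2-[1-(tert-butoxymethyl)-3-oxocyclopentyl]acetic acid
Conditions: H2 (1 atm), Pd/C, EtOAc, 25 °C
Reagents that add atoms: none
Why: Heterogeneous hydrogenation of the only C=C bond gives the cyclopentanone with C14 as CH2.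

Step 18
Reactants: 25 keto acid
Product: 26 2-[ring A]-2-[1-(tert-butoxymethyl)-3-(trifluoromethanesulfonyloxy)cyclopent-3-en-1-yl]acetic acid (C13=C16)
Conditions: LiHMDS (2.2 equiv), THF, −78 °C; PhNTf2, −78 → 0 °C; aq. NH4Cl
Reagents that add atoms: N-phenylbis(trifluoromethanesulfonimide), O=S(=O)(N(c1ccccc1)S(=O)(=O)C(F)(F)F)C(F)(F)F
Why: Kinetic enolisation of the carboxylate salt should occur at the unhindered C13, away from quaternary C8, and O-triflation then gives the C13=C16 enol triflate.

Step 19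
Reactants: 26 enol triflate acid
Product: 27 2-[ring A]-2-{1-(tert-butoxymethyl)-3-[(trimethylsilyl)methyl]cyclopent-3-en-1-yl}acetic acid
Conditions: Me3SiCH2MgCl (3 equiv), Pd(PPh3)4 (5 mol %), THF, 0 → 25 °C; aq. NH4Cl
Reagents that add atoms: (trimethylsilyl)methylmagnesium chloride, C[Si](C)(C)C[Mg]Cl
Why: Kumada–Corriu coupling of the enol triflate installs C17 as the allylsilane carbon, one equivalent of Grignard reagent being spent on the acid.

Step 20
Reactants: 27 allylsilane acid
Product: 29 α-diazoketone of 27 (C11(=O)–C12H=N2), via mixed anhydride 28 (not isolated)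
Conditions: i-BuOCOCl, Et3N, THF, −15 °C; then CH2N2, Et2O, 0 °C
Reagents that add atoms: diazomethane, C=[N+]=[N-]
Why: Acylation of diazomethane by the mixed carbonic anhydride (first stage of an Arndt–Eistert sequence) adds C12 without strongly acidic intermediates.

Step 21
Reactants: 29 allylsilane diazoketone
Product: 31 di-tert-butyl ester and tert-butyl ether of ent-7-hydroxy-11-oxo-6,7-secokaur-16-ene-6,19-dioic acid, via trimethylsilyl enol ether 30 (not isolated)
Conditions: BF3·OEt2 (0.2 equiv), CH2Cl2, −78 → −30 °C; then aq. citric acid, THF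
Reagents that add atoms: none
Why: BF3 binds the diazoketone oxygen, the diazonium enolate is attacked at C12 by the γ-carbon (C13) of the allylsilane with loss of N2, and the β-silyl cation at C16 collapses by silyl transfer to the enolate oxygen through a six-membered array, giving C16=C17 and enol ether 30, which is hydrolysed on work-up. The closest known reaction types are the Lewis acid-promoted cyclisation of unsaturated α-diazoketones and the intramolecular Hosomi–Sakurai reaction. Ring C closes in a 6-exo-trig mode with respect to the C13=C16 bond. The only new stereocentre, C13, is fixed by the cis-1,3 bridging forced by the C8–C9 tether, since only the ring face that carries C9 can be reached. The step needs γ-selectivity, secured by the β-silicon effect that directs bond formation to C13 and the new double bond to C16=C17, and chemoselectivity over Wolff rearrangement or C–H insertion, secured by the carbene-free cationic pathway at low temperature.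

Step 22
Reactants: 31 protected secokaurene
Product: 32 ent-7-hydroxy-11-oxo-6,7-secokaur-16-ene-6,19-dioic acid
Conditions: 85 % aq. H3PO4, toluene, 40 °C
Reagents that add atoms: none
Why: SN1-type cleavage of both tert-butyl esters and the tert-butyl ether by aqueous phosphoric acid, which should be mild enough to leave the 1,1-disubstituted alkene and the epimerisable C9 untouched.

Step 23
Reactants: 32 hydroxy diacid
Product: 33 ent-7,11-dioxo-6,7-secokaur-16-ene-6,19-dioic acid (target)
Conditions: Dess–Martin periodinane, CH2Cl2, 0 → 25 °C; aq. Na2S2O3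
Reagents that add atoms: none
Why: Dess–Martin oxidation of the neopentyl primary alcohol to the C7 aldehyde under neutral conditions, so that C9 next to the C11 ketone should not epimerise.

Compound list
1 | tert-butyl 3-methylbut-2-enoate | CC(C)=CC(=O)OC(C)(C)C | starting material
2 | tert-butyl (2E)-3-methyl-4-oxobut-2-enoate | O=C/C(C)=C/C(=O)OC(C)(C)C | intermediate
3 | tert-butyl acetate | CC(=O)OC(C)(C)C | starting material
4 | acrolein | C=CC=O | starting material
5 | tert-butyl 3-hydroxypent-4-enoate (racemic) | C=CC(O)CC(=O)OC(C)(C)C | intermediate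
6 | tert-butyl 3-oxopent-4-enoate | C=CC(=O)CC(=O)OC(C)(C)C | intermediate
7 | tert-butyl (2Z)-3-[(tert-butyldimethylsilyl)oxy]penta-2,4-dienoate | C=C/C(O[Si](C)(C)C(C)(C)C)=C/C(=O)OC(C)(C)C | intermediate
8 | Diels–Alder adduct (C10 CH3 α, CHO β; C5 ester α; C4 ester β) | O=C[C@]1(C)CC=C(O[Si](C)(C)C(C)(C)C)[C@H](C(=O)OC(C)(C)C)[C@H]1C(=O)OC(C)(C)C | intermediate
9 | C9=C11 methyl enol ether of 8 (E/Z mixture) | COC=C[C@]1(C)CC=C(O[Si](C)(C)C(C)(C)C)[C@H](C(=O)OC(C)(C)C)[C@H]1C(=O)OC(C)(C)C | intermediate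
10 | C4-methylated enol ether (C4 CH3 β, ester α) | COC=C[C@]1(C)CC=C(O[Si](C)(C)C(C)(C)C)[C@@](C)(C(=O)OC(C)(C)C)[C@H]1C(=O)OC(C)(C)C | intermediate
11 | enol triflate of 10 | COC=C[C@]1(C)CC=C(OS(=O)(=O)C(F)(F)F)[C@@](C)(C(=O)OC(C)(C)C)[C@H]1C(=O)OC(C)(C)C | intermediate
12 | C11 aldehyde (not isolated) | O=CC[C@]1(C)CC=C(OS(=O)(=O)C(F)(F)F)[C@@](C)(C(=O)OC(C)(C)C)[C@H]1C(=O)OC(C)(C)C | intermediate
13 | enol triflate acetic acid | OC(=O)C[C@]1(C)CC=C(OS(=O)(=O)C(F)(F)F)[C@@](C)(C(=O)OC(C)(C)C)[C@H]1C(=O)OC(C)(C)C | intermediate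
14 | 2-[(1S,2S,3R)-2,3-bis(tert-butoxycarbonyl)-1,3-dimethylcyclohexyl]acetic acid | OC(=O)C[C@]1(C)CCC[C@@](C)(C(=O)OC(C)(C)C)[C@H]1C(=O)OC(C)(C)C | intermediate
15 | 3-bromocyclopent-2-en-1-one | O=C1C=C(Br)CC1 | starting material
16 | (tributylstannyl)methanol | OC[Sn](CCCC)(CCCC)CCCC | starting material
17 | 3-(hydroxymethyl)cyclopent-2-en-1-one | O=C1C=C(CO)CC1 | intermediate
18 | 3-(tert-butoxymethyl)cyclopent-2-en-1-one | O=C1C=C(COC(C)(C)C)CC1 | intermediate
19 | (1S)-3-(tert-butoxymethyl)cyclopent-2-en-1-ol | O[C@@H]1C=C(COC(C)(C)C)CC1 | intermediate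
20 | allylic ester of 14 with 19 | O=C(C[C@]1(C)CCC[C@@](C)(C(=O)OC(C)(C)C)[C@H]1C(=O)OC(C)(C)C)O[C@@H]1C=C(COC(C)(C)C)CC1 | intermediate
21 | trimethylsilyl ketene acetal of 20 (not isolated) | C[Si](C)(C)OC(=C[C@]1(C)CCC[C@@](C)(C(=O)OC(C)(C)C)[C@H]1C(=O)OC(C)(C)C)O[C@@H]1C=C(COC(C)(C)C)CC1 | intermediate
22 | trimethylsilyl ester of 23 (not isolated) | C[Si](C)(C)OC(=O)[C@@H]([C@]1(C)CCC[C@@](C)(C(=O)OC(C)(C)C)[C@H]1C(=O)OC(C)(C)C)[C@@]1(COC(C)(C)C)C=CCC1 | intermediate
23 | Claisen acid (C13=C14) | OC(=O)[C@@H]([C@]1(C)CCC[C@@](C)(C(=O)OC(C)(C)C)[C@H]1C(=O)OC(C)(C)C)[C@@]1(COC(C)(C)C)C=CCC1 | intermediate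
24 | C16 enone acid | OC(=O)[C@@H]([C@]1(C)CCC[C@@](C)(C(=O)OC(C)(C)C)[C@H]1C(=O)OC(C)(C)C)[C@@]1(COC(C)(C)C)C=CC(=O)C1 | intermediate
25 | C16 cyclopentanone acid | OC(=O)[C@@H]([C@]1(C)CCC[C@@](C)(C(=O)OC(C)(C)C)[C@H]1C(=O)OC(C)(C)C)[C@@]1(COC(C)(C)C)CCC(=O)C1 | intermediate
26 | C13=C16 enol triflate acid | OC(=O)[C@@H]([C@]1(C)CCC[C@@](C)(C(=O)OC(C)(C)C)[C@H]1C(=O)OC(C)(C)C)[C@@]1(COC(C)(C)C)CC=C(OS(=O)(=O)C(F)(F)F)C1 | intermediate
27 | allylsilane acid | OC(=O)[C@@H]([C@]1(C)CCC[C@@](C)(C(=O)OC(C)(C)C)[C@H]1C(=O)OC(C)(C)C)[C@@]1(COC(C)(C)C)CC=C(C[Si](C)(C)C)C1 | intermediate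
28 | isobutyl carbonic mixed anhydride of 27 (not isolated) | CC(C)COC(=O)OC(=O)[C@@H]([C@]1(C)CCC[C@@](C)(C(=O)OC(C)(C)C)[C@H]1C(=O)OC(C)(C)C)[C@@]1(COC(C)(C)C)CC=C(C[Si](C)(C)C)C1 | intermediate
29 | allylsilane α-diazoketone | [N-]=[N+]=CC(=O)[C@@H]([C@]1(C)CCC[C@@](C)(C(=O)OC(C)(C)C)[C@H]1C(=O)OC(C)(C)C)[C@@]1(COC(C)(C)C)CC=C(C[Si](C)(C)C)C1 | intermediate
30 | C11 trimethylsilyl enol ether of 31 (not isolated) | C=C1C[C@]2(COC(C)(C)C)C[C@H]1C=C(O[Si](C)(C)C)[C@H]2[C@]1(C)CCC[C@@](C)(C(=O)OC(C)(C)C)[C@H]1C(=O)OC(C)(C)C | intermediate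
31 | di-tert-butyl ester, tert-butyl ether of ent-7-hydroxy-11-oxo-6,7-secokaur-16-ene-6,19-dioic acid | C=C1C[C@]2(COC(C)(C)C)C[C@H]1CC(=O)[C@H]2[C@]1(C)CCC[C@@](C)(C(=O)OC(C)(C)C)[C@H]1C(=O)OC(C)(C)C | intermediate
32 | ent-7-hydroxy-11-oxo-6,7-secokaur-16-ene-6,19-dioic acid | C=C1C[C@]2(CO)C[C@H]1CC(=O)[C@H]2[C@]1(C)CCC[C@@](C)(C(=O)O)[C@H]1C(=O)O | intermediate
33 | ent-7,11-dioxo-6,7-secokaur-16-ene-6,19-dioic acid | C=C1C[C@]2(C=O)C[C@H]1CC(=O)[C@H]2[C@]1(C)CCC[C@@](C)(C(=O)O)[C@H]1C(=O)O | target

Total step count: 23. Longest linear sequence: 19 steps (steps 2–10, then 14–23).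

Steps most likely to fail

Step 21. The allylsilane may be protodesilylated before C–C bond formation, or the diazoketone may decompose by Wolff rearrangement. The fallback sets out from 29 and comes back at 31. Decomposition of 29 with Rh2(OAc)4 in CH2Cl2 gives, by intramolecular cyclopropanation of the C13=C16 bond, the trachylobane-type cyclopropyl ketone F1. Bu4NF/AcOH in THF then attacks silicon and opens the C12–C16 bond, with C16=C17 forming and the C11 enolate being protonated, to give 31.

Step 15. Enolisation of the neopentyl ester may be incomplete, or competing transition-state geometries may erode the C9 configuration. The fallback sets out from 14 and comes back at 23. Acid 14 is reduced with BH3·SMe2 to the alcohol F2 and oxidised (Dess–Martin) to the aldehyde F3. Heating F3 with 19 and catalytic propanoic acid in xylene, with azeotropic removal of water, forms the allyl vinyl ether F4 in the flask, which undergoes the aliphatic Claisen rearrangement to the aldehyde F5. Pinnick oxidation of F5 gives 23.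

Step 18. Enolisation may lose regiocontrol (C15 against C13), or the carboxylate may be sulfonylated. The fallback sets out from 24 and comes back at 26. Conjugate reduction of enone 24 with [(Ph3P)CuH]6 (or LiB(s-Bu)3H) generates the C13 enolate regiospecifically, and it is trapped in the same flask with PhNTf2; this fallback makes no new compound (F0).

Further compounds
F1 | step 21 | cyclopropyl ketone (C12–C13–C16 cyclopropane, CH2SiMe3 on C16) | C[Si](C)(C)C[C@]13C[C@]2(COC(C)(C)C)C[C@H]1[C@H]3C(=O)[C@H]2[C@]1(C)CCC[C@@](C)(C(=O)OC(C)(C)C)[C@H]1C(=O)OC(C)(C)C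
F2 | step 15 | di-tert-butyl (1R,2S,3S)-3-(2-hydroxyethyl)-1,3-dimethylcyclohexane-1,2-dicarboxylate | OCC[C@]1(C)CCC[C@@](C)(C(=O)OC(C)(C)C)[C@H]1C(=O)OC(C)(C)C
F3 | step 15 | di-tert-butyl (1R,2S,3S)-1,3-dimethyl-3-(2-oxoethyl)cyclohexane-1,2-dicarboxylate | O=CC[C@]1(C)CCC[C@@](C)(C(=O)OC(C)(C)C)[C@H]1C(=O)OC(C)(C)C
F4 | step 15 | allyl vinyl ether of F3 with 19 (E/Z mixture) | C(=C[C@]1(C)CCC[C@@](C)(C(=O)OC(C)(C)C)[C@H]1C(=O)OC(C)(C)C)O[C@@H]1C=C(COC(C)(C)C)CC1
F5 | step 15 | C11 aldehyde corresponding to 23 | O=C[C@@H]([C@]1(C)CCC[C@@](C)(C(=O)OC(C)(C)C)[C@H]1C(=O)OC(C)(C)C)[C@@]1(COC(C)(C)C)C=CCC1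
F0 | step 18 | none | none
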